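**Retrosynthetic overview**
Rings: A = oxygenated benzo ring (C4a–C8a); C = dihydropyran (O1, C2, C3, C4, C4a, C8a); B = pentasubstituted aryl ring (C1'–C6'); D = 2,2-dimethylpyran on O4'/C5'.
Endgame: 20 comes from two aromatic Claisen events on ring B. The O3'-(1,1-dimethylallyl) ether gives the C2'-prenyl group, and the O4'-(1,1-dimethylpropargyl) ether gives ring D at C5'.
Core: (2S)-flavan 10 comes from 1-arylindan-1-yl hydroperoxide 8 by oxygen insertion (aryl C→O 1,2-shift, five-membered carbocycle to six-membered oxacycle), followed by asymmetric ion-pair hydride capture of the oxocarbenium ion.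
Enabling feature: O1 lies between aromatic C8a of ring A and C2, which bears ring B, so deleting O1 gives a 1-arylindane. The cation at C2 is stabilised by O1 and is planar, so racemic 8 converges on one configuration of the only stereocentre. O4' (para to C1') is carried as a tosylate so that ring B neither migrates nor labilises C2–O1.
8 comes from tertiary alcohol 7, and 7 from the aryl Grignard of 5 plus indanone 2. Ring order: A, B and the carbocycle are bought, then C (step 6), then D (step 12).

Key step: step 6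

Assumption: the sense of induction of the chiral acid cannot be predicted with certainty, so the catalyst antipode that delivers hydride to the Re face of C2 (2S) is meant; tert-butyl 2-methylbut-3-en-2-yl carbonate and 3-chloro-3-methylbut-1-yne are taken as purchasable reagents.

**Step 1**
Reactants: 1 6-hydroxy-1-indanone
Product: 2 6-(triisopropylsilyloxy)-1-indanone
Conditions: TIPSCl, imidazole, DMF, rt
Reagents that add atoms: triisopropylsilyl chloride, CC(C)[Si](Cl)(C(C)C)C(C)C
Why: Standard silylation of a phenol; the bulky aryl silyl ether should survive Grignard addition, dilute acid, hydrogenolysis and mild base, and is removed by fluoride at the end.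

**Step 2**
Reactants: 3 2-(benzyloxy)phenol
Product: 4 2-(benzyloxy)-4-iodophenol
Conditions: NIS, TsOH·H2O (cat.), MeCN, rt
Reagents that add atoms: N-iodosuccinimide, O=C1CCC(=O)N1I
Why: In this electrophilic aromatic iodination the free hydroxyl directs para more strongly than the benzyl ether, so iodine marks the future C1' para to O4' and the two catechol oxygens are differentiated from the start.

**Step 3**
Reactants: 4 2-(benzyloxy)-4-iodophenol
Product: 5 2-(benzyloxy)-4-iodophenyl 4-methylbenzenesulfonate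
Conditions: TsCl, Et3N, DMAP (cat.), CH2Cl2, 0 °C to rt
Reagents that add atoms: 4-toluenesulfonyl chloride, Cc1ccc(cc1)S(Cl)(=O)=O
Why: O-sulfonylation of a phenol turns O4' into an electron-withdrawing, non-migrating group that is needed in step 6.

**Step 4**
Reactants: 5 2-(benzyloxy)-4-iodophenyl 4-methylbenzenesulfonate; 2 6-(triisopropylsilyloxy)-1-indanone
Product: 7 rac-1-[3-(benzyloxy)-4-(tosyloxy)phenyl]-6-(triisopropylsilyloxy)indan-1-ol, via arylmagnesium chloride 6 (not isolated)
Conditions: 5, i-PrMgCl·LiCl, THF, −30 °C; then 2, LaCl3·2LiCl, −30 to 0 °C; aq NH4Cl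
Reagents that add atoms: none
Why: Iodine–magnesium exchange tolerates the aryl tosylate at low temperature and the lanthanum-assisted Grignard 1,2-addition outruns enolisation of the indanone; the new carbinol centre is racemic and is erased in step 6.

**Step 5**
Reactants: 7 rac-1-[3-(benzyloxy)-4-(tosyloxy)phenyl]-6-(triisopropylsilyloxy)indan-1-ol
Product: 8 rac-1-[3-(benzyloxy)-4-(tosyloxy)phenyl]-6-(triisopropylsilyloxy)indan-1-yl hydroperoxide
Conditions: 50% aq H2O2, H2SO4 (cat.), Et2O, 0 °C
Reagents that add atoms: hydrogen peroxide, OO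
Why: In this acid-catalysed perhydrolysis (SN1) of a tertiary, doubly benzylic alcohol the cation is captured by the more nucleophilic hydrogen peroxide, as known for 1,1-diarylalkanols; the configuration is irrelevant.

**Step 6**
Reactants: 8 rac-1-[3-(benzyloxy)-4-(tosyloxy)phenyl]-6-(triisopropylsilyloxy)indan-1-yl hydroperoxide
Product: 10 (2S)-2-[3-(benzyloxy)-4-(tosyloxy)phenyl]-7-(triisopropylsilyloxy)chroman, via oxocarbenium ion 9 (not isolated)
Conditions: chiral IDPi Brønsted acid (5 mol %, antipode giving 2S), Et3SiH (1.5 equiv), CH2Cl2, −40 to −20 °C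
Reagents that add atoms: none
Why: Proposed new method: the confined chiral acid (or the silylium ion pair it forms with Et3SiH) activates the distal peroxide oxygen of 8, and C8a of ring A shifts from C2 to the proximal oxygen as the O–O bond breaks (Hock/Criegee 1,2-aryl shift), which inserts O1 into the C8a–C2 bond and turns the five-membered carbocycle into six-membered ring C as oxocarbenium ion 9. The closest known reactions are the Lewis-acid-promoted Hock rearrangement of indanyl and tetralinyl hydroperoxides with in situ capture of the cyclic oxocarbenium ion by silicon nucleophiles, and IDPi catalysis through cyclic oxocarbenium ion pairs; merging them with a silane as hydride donor is new. No ring is closed end to end, because ring C forms by 5→6 enlargement through the 1,2-shift, so no competing ring size can arise. The only stereocentre, C2, is planar in 9, so both enantiomers of 8 converge, and the chiral counter-anion should shield the Si face so that hydride enters at the Re face and gives 2S. The step needs migration of ring A rather than ring B or C3, and this is secured by the tosylate on O4' (para to C1'), which lowers the migratory aptitude of ring B, while C8a carries an ortho-alkyl group and only a meta silyloxy group. The same tosylate keeps the C2–O1 bond of 10 from ionising in the acid, so the new stereocentre should not be scrambled.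

**Step 7**
Reactants: 10 (2S)-2-[3-(benzyloxy)-4-(tosyloxy)phenyl]-7-(triisopropylsilyloxy)chroman
Product: 11 (2S)-2-[3-hydroxy-4-(tosyloxy)phenyl]-7-(triisopropylsilyloxy)chroman
Conditions: H2 (1 atm), 10% Pd/C, EtOAc, rt
Reagents that add atoms: none
Why: Hydrogenolysis of the benzyl aryl ether frees O3' only; the aryl tosylate and silyl ether are inert and the electron-poor ring B slows hydrogenolysis of C2–O1, so C2 is untouched.

**Step 8**
Reactants: 11 (2S)-2-[3-hydroxy-4-(tosyloxy)phenyl]-7-(triisopropylsilyloxy)chroman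
Product: 12 (2S)-2-[3-(2-methylbut-3-en-2-yloxy)-4-(tosyloxy)phenyl]-7-(triisopropylsilyloxy)chroman
Conditions: tert-butyl 2-methylbut-3-en-2-yl carbonate, Pd(PPh3)4 (5 mol %), THF, 0 °C
Reagents that add atoms: tert-butyl 2-methylbut-3-en-2-yl carbonate, CC(C)(C)OC(=O)OC(C)(C)C=C
Why: In this palladium-catalysed decarboxylative O-allylation (Tsuji–Trost type) the phenoxide attacks the more substituted terminus of the 1,1-dimethylallyl complex at low temperature and gives the tertiary ether without external base.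

**Step 9**
Reactants: 12 (2S)-2-[3-(2-methylbut-3-en-2-yloxy)-4-(tosyloxy)phenyl]-7-(triisopropylsilyloxy)chroman
Product: 14 (2S)-2-[3-hydroxy-2-(3-methylbut-2-enyl)-4-(tosyloxy)phenyl]-7-(triisopropylsilyloxy)chroman, via ortho-dienone 13 (not isolated)
Conditions: toluene, 110 °C
Reagents that add atoms: none
Why: In this aromatic Claisen rearrangement only C2' of the two ortho positions of O3' bears hydrogen (C4' carries the tosylate), so the [3,3] shift with allyl inversion and tautomerisation of 13 places a linear prenyl group at C2'.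

**Step 10**
Reactants: 14 (2S)-2-[3-hydroxy-2-(3-methylbut-2-enyl)-4-(tosyloxy)phenyl]-7-(triisopropylsilyloxy)chroman
Product: 15 (2S)-2-[3,4-dihydroxy-2-(3-methylbut-2-enyl)phenyl]-7-(triisopropylsilyloxy)chroman
Conditions: Mg, MeOH, rt, short contact; aq NH4Cl
Reagents that add atoms: none
Why: Reductive S–O cleavage of the aryl tosylate by magnesium in methanol (electron transfer) leaves the isolated alkene, the hindered silyl ether and the benzylic ether alone; prompt quenching keeps the O4' phenoxide from opening ring C through a para-quinone methide.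

**Step 11**
Reactants: 15 (2S)-2-[3,4-dihydroxy-2-(3-methylbut-2-enyl)phenyl]-7-(triisopropylsilyloxy)chroman
Product: 16 (2S)-2-[3-hydroxy-2-(3-methylbut-2-enyl)-4-(2-methylbut-3-yn-2-yloxy)phenyl]-7-(triisopropylsilyloxy)chroman
Conditions: 3-chloro-3-methylbut-1-yne (1.05 equiv), CuCl2·2H2O (1 mol %), DBU, MeCN, −5 °C, Ar
Reagents that add atoms: 3-chloro-3-methylbut-1-yne, CC(C)(Cl)C#C
Why: In this copper-catalysed propargylic etherification O4'–H has the free neighbour C5'–H while O3'–H is flanked by the prenyl group, so the bulky tertiary electrophile should take the less hindered oxygen; low temperature and exclusion of air guard against ring opening at C2 and catechol oxidation.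

**Step 12**
Reactants: 16 (2S)-2-[3-hydroxy-2-(3-methylbut-2-enyl)-4-(2-methylbut-3-yn-2-yloxy)phenyl]-7-(triisopropylsilyloxy)chroman
Product: 19 7-O-triisopropylsilyl kazinol B, via allenylphenol 17 (not isolated), via ortho-quinone methide 18 (not isolated)
Conditions: o-xylene, 140 °C
Reagents that add atoms: none
Why: In this propargyl Claisen cascade the [3,3] shift goes to C5' (the only free ortho position of O4'), tautomerisation gives 17, a 1,5-hydrogen shift gives 18, and oxa-6π electrocyclisation closes ring D under neutral conditions that do not touch C2.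

**Step 13**
Reactants: 19 7-O-triisopropylsilyl kazinol B
Product: 20 kazinol B
Conditions: TBAF, AcOH (1:1), THF, 0 °C
Reagents that add atoms: none
Why: Buffered fluoride cleaves the aryl silyl ether without acid, so the ortho-prenylphenol does not cyclise, and O4' is now alkylated, so C2 stays configurationally stable.

**Compound list**
1 | 6-hydroxy-1-indanone | O=C1CCc2ccc(O)cc12 | starting material
2 | 6-(triisopropylsilyloxy)-1-indanone | O=C1CCc2ccc(O[Si](C(C)C)(C(C)C)C(C)C)cc12 | intermediate
3 | 2-(benzyloxy)phenol | Oc1ccccc1OCc1ccccc1 | starting material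
4 | 2-(benzyloxy)-4-iodophenol | Oc1ccc(I)cc1OCc1ccccc1 | intermediate
5 | 2-(benzyloxy)-4-iodophenyl 4-methylbenzenesulfonate | Cc1ccc(cc1)S(=O)(=O)Oc1ccc(I)cc1OCc1ccccc1 | intermediate
6 | [3-(benzyloxy)-4-(tosyloxy)phenyl]magnesium chloride | Cc1ccc(cc1)S(=O)(=O)Oc1ccc([Mg]Cl)cc1OCc1ccccc1 | intermediate
7 | rac-1-[3-(benzyloxy)-4-(tosyloxy)phenyl]-6-(triisopropylsilyloxy)indan-1-ol | Cc1ccc(cc1)S(=O)(=O)Oc1ccc(cc1OCc1ccccc1)C1(O)CCc2ccc(O[Si](C(C)C)(C(C)C)C(C)C)cc12 | intermediate
8 | rac-1-[3-(benzyloxy)-4-(tosyloxy)phenyl]-6-(triisopropylsilyloxy)indan-1-yl hydroperoxide | Cc1ccc(cc1)S(=O)(=O)Oc1ccc(cc1OCc1ccccc1)C1(OO)CCc2ccc(O[Si](C(C)C)(C(C)C)C(C)C)cc12 | intermediate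
9 | 2-[3-(benzyloxy)-4-(tosyloxy)phenyl]-7-(triisopropylsilyloxy)-3,4-dihydrochromenylium (oxocarbenium ion, paired with the chiral anion) | Cc1ccc(cc1)S(=O)(=O)Oc1ccc(cc1OCc1ccccc1)C1=[O+]c2cc(O[Si](C(C)C)(C(C)C)C(C)C)ccc2CC1 | intermediate
10 | (2S)-2-[3-(benzyloxy)-4-(tosyloxy)phenyl]-7-(triisopropylsilyloxy)chroman | Cc1ccc(cc1)S(=O)(=O)Oc1ccc(cc1OCc1ccccc1)[C@@H]1CCc2ccc(O[Si](C(C)C)(C(C)C)C(C)C)cc2O1 | intermediate
11 | (2S)-2-[3-hydroxy-4-(tosyloxy)phenyl]-7-(triisopropylsilyloxy)chroman | Cc1ccc(cc1)S(=O)(=O)Oc1ccc(cc1O)[C@@H]1CCc2ccc(O[Si](C(C)C)(C(C)C)C(C)C)cc2O1 | intermediate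
12 | (2S)-2-[3-(2-methylbut-3-en-2-yloxy)-4-(tosyloxy)phenyl]-7-(triisopropylsilyloxy)chroman | Cc1ccc(cc1)S(=O)(=O)Oc1ccc(cc1OC(C)(C)C=C)[C@@H]1CCc2ccc(O[Si](C(C)C)(C(C)C)C(C)C)cc2O1 | intermediate
13 | 6-prenylcyclohexa-2,4-dienone from the [3,3] shift (C2' sp3, configuration there undefined) | CC(C)=CCC1C(=O)C(OS(=O)(=O)c2ccc(C)cc2)=CC=C1[C@@H]1CCc2ccc(O[Si](C(C)C)(C(C)C)C(C)C)cc2O1 | intermediate
14 | (2S)-2-[3-hydroxy-2-(3-methylbut-2-enyl)-4-(tosyloxy)phenyl]-7-(triisopropylsilyloxy)chroman | CC(C)=CCc1c([C@@H]2CCc3ccc(O[Si](C(C)C)(C(C)C)C(C)C)cc3O2)ccc(OS(=O)(=O)c2ccc(C)cc2)c1O | intermediate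
15 | (2S)-2-[3,4-dihydroxy-2-(3-methylbut-2-enyl)phenyl]-7-(triisopropylsilyloxy)chroman | CC(C)=CCc1c([C@@H]2CCc3ccc(O[Si](C(C)C)(C(C)C)C(C)C)cc3O2)ccc(O)c1O | intermediate
16 | (2S)-2-[3-hydroxy-2-(3-methylbut-2-enyl)-4-(2-methylbut-3-yn-2-yloxy)phenyl]-7-(triisopropylsilyloxy)chroman | CC(C)=CCc1c([C@@H]2CCc3ccc(O[Si](C(C)C)(C(C)C)C(C)C)cc3O2)ccc(OC(C)(C)C#C)c1O | intermediate
17 | C5'-(3-methylbuta-1,2-dienyl)catechol (allenylphenol) | CC(C)=CCc1c([C@@H]2CCc3ccc(O[Si](C(C)C)(C(C)C)C(C)C)cc3O2)cc(C=C=C(C)C)c(O)c1O | intermediate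
18 | ortho-quinone methide with C4'=O and C5'=CH–CH=CMe2 | CC(C)=CCC1=C(O)C(=O)C(=CC=C(C)C)C=C1[C@@H]1CCc2ccc(O[Si](C(C)C)(C(C)C)C(C)C)cc2O1 | intermediate
19 | 7-O-triisopropylsilyl kazinol B | CC(C)=CCc1c([C@@H]2CCc3ccc(O[Si](C(C)C)(C(C)C)C(C)C)cc3O2)cc2c(c1O)OC(C)(C)C=C2 | intermediate
20 | kazinol B, (2S) | CC(C)=CCc1c([C@@H]2CCc3ccc(O)cc3O2)cc2c(c1O)OC(C)(C)C=C2 | target

**Step count**
Total steps: 13. Longest linear sequence: 12 steps (3 to 20, steps 2–13).

**Steps most likely to fail**

1. Step 6. The hydroperoxide may ionise at C–O and lose hydrogen peroxide, followed by ionic hydrogenation of the carbocation. Ring B may migrate in part. The facial discrimination in the ion pair may be weak. The fallback keeps the ring enlargement but separates it from the stereochemical event, and it uses known chemistry. It sets out from 8, which is treated with catalytic BF3·OEt2 in CH2Cl2 over 4 Å molecular sieves. This is an achiral Hock rearrangement, and the 2-hydroxyflavan dehydrates to the cyclic enol ether 2-[3-(benzyloxy)-4-(tosyloxy)phenyl]-7-(triisopropylsilyloxy)-4H-chromene F1. Iridium-catalysed asymmetric hydrogenation of this 2-aryl-4H-chromene (Ir–phosphinooxazoline BArF complex, H2 50 bar, CH2Cl2) then sets C2. The route is rejoined at 10.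

2. Step 5. Water may be eliminated to the indene, and the O–O bond may be cleaved prematurely in the aqueous acidic peroxide. The fallback sets out from 7, which is deliberately dehydrated (TsOH cat., toluene, 60 °C) to the 3-aryl-6-(triisopropylsilyloxy)-1H-indene F2. Cobalt-catalysed Markovnikov hydroperoxysilylation (Mukaiyama–Isayama conditions: Co(thd)2, O2, Et3SiH, 1,2-dichloroethane, rt) gives the tertiary triethylsilyl peroxide F3. Mild methanolysis (PPTS, MeOH, 0 °C) then frees the hydroperoxide. The route is rejoined at 8.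

3. Step 11. Discrimination between the two catechol hydroxyls may be poor, double alkylation may occur, and copper may oxidise the catechol. The fallback removes the selectivity question with a protecting group that cannot migrate. It sets out from 14, whose O3'–H is converted with SEMCl and i-Pr2NEt (CH2Cl2, reflux) into the 3'-O-SEM 4'-O-tosyl flavan F4. Mg/MeOH then gives the 4'-phenol F5, and the same copper-catalysed propargylation, now with a single free hydroxyl, gives the 4'-O-(1,1-dimethylpropargyl) ether F6. Heating in o-xylene at 140 °C gives the doubly protected chromene F7. Excess TBAF (THF/DMPU, 50 °C) removes the SEM and TIPS groups together. The route is rejoined at 20.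

**Further compounds**
F1 | step 6 | 2-[3-(benzyloxy)-4-(tosyloxy)phenyl]-7-(triisopropylsilyloxy)-4H-chromene | Cc1ccc(cc1)S(=O)(=O)Oc1ccc(cc1OCc1ccccc1)C1=CCc2ccc(O[Si](C(C)C)(C(C)C)C(C)C)cc2O1
F2 | step 5 | 3-[3-(benzyloxy)-4-(tosyloxy)phenyl]-6-(triisopropylsilyloxy)-1H-indene (silyloxy group para to the CH2-bearing ring carbon, as in 7) | Cc1ccc(cc1)S(=O)(=O)Oc1ccc(cc1OCc1ccccc1)C1=CCc2ccc(O[Si](C(C)C)(C(C)C)C(C)C)cc12
F3 | step 5 | rac-1-[3-(benzyloxy)-4-(tosyloxy)phenyl]-6-(triisopropylsilyloxy)indan-1-yl triethylsilyl peroxide | CC[Si](CC)(CC)OOC1(CCc2ccc(O[Si](C(C)C)(C(C)C)C(C)C)cc12)c1ccc(OS(=O)(=O)c2ccc(C)cc2)c(OCc2ccccc2)c1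
F4 | step 11 | (2S)-2-[2-(3-methylbut-2-enyl)-3-(2-trimethylsilylethoxymethoxy)-4-(tosyloxy)phenyl]-7-(triisopropylsilyloxy)chroman | CC(C)=CCc1c([C@@H]2CCc3ccc(O[Si](C(C)C)(C(C)C)C(C)C)cc3O2)ccc(OS(=O)(=O)c2ccc(C)cc2)c1OCOCC[Si](C)(C)C
F5 | step 11 | (2S)-2-[4-hydroxy-2-(3-methylbut-2-enyl)-3-(2-trimethylsilylethoxymethoxy)phenyl]-7-(triisopropylsilyloxy)chroman | CC(C)=CCc1c([C@@H]2CCc3ccc(O[Si](C(C)C)(C(C)C)C(C)C)cc3O2)ccc(O)c1OCOCC[Si](C)(C)C
F6 | step 11 | (2S)-2-[2-(3-methylbut-2-enyl)-4-(2-methylbut-3-yn-2-yloxy)-3-(2-trimethylsilylethoxymethoxy)phenyl]-7-(triisopropylsilyloxy)chroman | CC(C)=CCc1c([C@@H]2CCc3ccc(O[Si](C(C)C)(C(C)C)C(C)C)cc3O2)ccc(OC(C)(C)C#C)c1OCOCC[Si](C)(C)C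
F7 | step 11 | 3'-O-SEM-7-O-TIPS kazinol B | CC(C)=CCc1c([C@@H]2CCc3ccc(O[Si](C(C)C)(C(C)C)C(C)C)cc3O2)cc2c(c1OCOCC[Si](C)(C)C)OC(C)(C)C=C2
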